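**Strategy.** The central quinone ring is a masked cyclohexane-1,2,4,5-tetraone: each aryl-bearing ring carbon (C3, C6) lies between two oxygenated carbons (C1, C2, C4, C5), so every C(aryl)–C(O) ring bond is a Claisen retron. The ring is therefore assembled in one operation from 1,4-bis(4-methoxyphenyl)butane-2,3-dione and diethyl oxalate. An intermolecular Claisen condensation gives an open-chain trioxo ester, whose second benzylic enolate closes the ring by Dieckmann attack on the ester carbonyl. Demethylation gives atromentin, whose two acidic enol hydroxyls are acylated last with (2Z,4S,5S)-4,5-epoxyhex-2-enoyl chloride, made by Sharpless epoxidation and Still–Gennari olefination.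

Key step: step 2

Remark on the chemistry: in 2,5-dihydroxy-3,6-diaryl-1,4-benzoquinones the enol and carbonyl carbons exchange by degenerate tautomerism. The bond closed in step 2 therefore becomes one of the two equivalent aryl-carbon/quinone-carbonyl bonds of the target once the enol oxygens are acylated.

**Step 1**
Reactants: 1 4-methoxybenzylmagnesium chloride (THF solution, 2.3 equiv); 2 N,N'-dimethoxy-N,N'-dimethyloxalamide
Product: 3 1,4-bis(4-methoxyphenyl)butane-2,3-dione
Conditions: THF, −78 °C to 0 °C, Ar; sat. aq. NH4Cl, 0 °C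
Reagents that add atoms: none
Why: Weinreb ketone synthesis on the bis-Weinreb amide of oxalic acid: each benzyl Grignard addition should stop at a magnesium-chelated tetrahedral intermediate, and both collapse only on work-up to the 1,2-diketone.

**Step 2**
Reactants: 3 1,4-bis(4-methoxyphenyl)butane-2,3-dione; 4 diethyl oxalate (1.5 equiv)
Product: 6 2,5-dihydroxy-3,6-bis(4-methoxyphenyl)-1,4-benzoquinone, via open-chain trioxo ester 5 (not isolated)
Conditions: NaOEt (2.5 equiv), EtOH–THF, slow addition of 3, 0 °C to 60 °C, N2; then 1 M HCl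
Reagents that add atoms: none
Why: Ethoxide converts 3 into its benzylic enolate, which is C-acylated by diethyl oxalate (intermolecular Claisen condensation) to the open-chain trioxo ester 5; the second benzylic enolate of 5 then attacks the remaining ester carbonyl (Dieckmann condensation), forming the ring bond between an aryl-bearing carbon and a carbonyl carbon and expelling ethoxide. The closest known reaction type is the alkoxide-mediated double Claisen condensation of bis-benzylic ketones with dialkyl oxalates, as in the formation of 3,5-diarylcyclopentane-1,2,4-triones from 1,3-diarylacetones. The six-membered ring closes in a 6-(enolendo)-exo-trig mode. No stereocentre is created. The step needs C- over O-acylation and Claisen over aldol reactivity: all condensations and any O-acyl or lactone by-products are reversible under ethoxide, whereas the cyclised tetraone is removed irreversibly as the doubly deprotonated dihydroxyquinone (a twofold vinylogous acid), and the symmetry of 3 and of the oxalate removes any regiochemical question.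

**Step 3**
Reactants: 6 2,5-dihydroxy-3,6-bis(4-methoxyphenyl)-1,4-benzoquinone
Product: 7 atromentin, 2,5-dihydroxy-3,6-bis(4-hydroxyphenyl)-1,4-benzoquinone
Conditions: BBr3 (6 equiv), CH2Cl2, −78 °C to rt; H2O, 0 °C
Reagents that add atoms: none
Why: Lewis acid-mediated aryl methyl ether cleavage (bromide attacks the O-methyl group of the aryl ether–borane adduct); the quinone enol hydroxyls are held as borates and should be released on hydrolysis.

**Step 4**
Reactants: 8 (E)-but-2-en-1-ol
Product: 9 [(2S,3S)-3-methyloxiran-2-yl]methanol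
Conditions: Ti(Oi-Pr)4 (5 mol%), L-(+)-diisopropyl tartrate (6 mol%), t-BuOOH (anhydrous), 4 Å MS, CH2Cl2, −20 °C; non-aqueous work-up, distillation
Reagents that add atoms: tert-butyl hydroperoxide, CC(C)(C)OO
Why: Sharpless asymmetric epoxidation: the titanium/L-(+)-tartrate complex binds the allylic alkoxide and delivers the peroxide oxygen to one enantioface of the E-alkene, which should set both epoxide stereocentres as (2S,3S), trans by stereospecific syn-addition.

**Step 5**
Reactants: 9 [(2S,3S)-3-methyloxiran-2-yl]methanol; 10 methyl 2-[bis(2,2,2-trifluoroethoxy)phosphoryl]acetate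
Product: 12 methyl (2Z,4S,5S)-4,5-epoxyhex-2-enoate, via epoxy aldehyde 11 (not isolated)
Conditions: (i) TPAP (5 mol%), NMO (1.5 equiv), 4 Å MS, CH2Cl2, 0 °C to rt; short silica pad, cold concentration; (ii) 10, KHMDS, 18-crown-6, THF, −78 °C
Reagents that add atoms: none
Why: Ley–Griffith oxidation should give the volatile epoxy aldehyde without touching the epoxide, and the Still–Gennari olefination (electron-poor phosphonate, dissociated potassium counter-ion) eliminates irreversibly from the kinetic adduct to give the Z-enoate; both stereocentres are carried through unchanged.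

**Step 6**
Reactants: 12 methyl (2Z,4S,5S)-4,5-epoxyhex-2-enoate
Product: 13 sodium (2Z,4S,5S)-4,5-epoxyhex-2-enoate
Conditions: NaOH (1.0 equiv), THF–H2O, 0 °C; freeze-drying, drying in vacuo
Reagents that add atoms: sodium hydroxide, [Na+].[OH-]
Why: Saponification (BAc2) with one equivalent of hydroxide at 0 °C should cleave the methyl ester faster than the epoxide or the Z-alkene reacts, and isolation as the sodium salt avoids the free acid, which could lactonise onto the epoxide.

**Step 7**
Reactants: 7 atromentin; 13 sodium (2Z,4S,5S)-4,5-epoxyhex-2-enoate (2.2 equiv)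
Product: 15 2,5-bis[(2Z,4S,5S)-4,5-epoxyhex-2-enoyloxy]-3,6-bis(4-hydroxyphenyl)-1,4-benzoquinone (CNP0407724.1), via acid chloride 14 (not isolated)
Conditions: (i) 13, (COCl)2 (2.1 equiv), DMF (cat.), CH2Cl2, 0 °C; (ii) 7, i-Pr2NEt (2.0 equiv), THF, −40 °C to 0 °C; pH 4 buffer work-up
Reagents that add atoms: none
Why: The carboxylate salt and oxalyl chloride should give the acid chloride without free HCl (sparing the epoxide and the Z-alkene), and exactly two equivalents of amine ionise only the two vinylogous-acid enol hydroxyls (pKa about 3–5 against about 10 for the phenols), whose oxyanions are O-acylated to the 2,5-diacyloxy-1,4-quinone (enol ester formation with an acid chloride, the usual outcome for 2,5-dihydroxy-1,4-benzoquinones) while the neutral phenols stay unreactive at low temperature without free base.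

**Compound list**
1 | 4-methoxybenzylmagnesium chloride | COc1ccc(C[Mg]Cl)cc1 | starting material
2 | N,N'-dimethoxy-N,N'-dimethyloxalamide | CON(C)C(=O)C(=O)N(C)OC | starting material
3 | 1,4-bis(4-methoxyphenyl)butane-2,3-dione | COc1ccc(CC(=O)C(=O)Cc2ccc(OC)cc2)cc1 | intermediate
4 | diethyl oxalate | CCOC(=O)C(=O)OCC | starting material
5 | ethyl 3,6-bis(4-methoxyphenyl)-2,4,5-trioxohexanoate (open-chain trioxo ester, not isolated) | CCOC(=O)C(=O)C(c1ccc(OC)cc1)C(=O)C(=O)Cc1ccc(OC)cc1 | intermediate
6 | 2,5-dihydroxy-3,6-bis(4-methoxyphenyl)-1,4-benzoquinone | COc1ccc(cc1)C1=C(O)C(=O)C(c2ccc(OC)cc2)=C(O)C1=O | intermediate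
7 | atromentin, 2,5-dihydroxy-3,6-bis(4-hydroxyphenyl)-1,4-benzoquinone | Oc1ccc(cc1)C1=C(O)C(=O)C(c2ccc(O)cc2)=C(O)C1=O | intermediate
8 | (E)-but-2-en-1-ol | C/C=C/CO | starting material
9 | [(2S,3S)-3-methyloxiran-2-yl]methanol | C[C@@H]1O[C@H]1CO | intermediate
10 | methyl 2-[bis(2,2,2-trifluoroethoxy)phosphoryl]acetate | COC(=O)CP(=O)(OCC(F)(F)F)OCC(F)(F)F | starting material
11 | (2R,3S)-3-methyloxirane-2-carbaldehyde (epoxy aldehyde, not isolated) | C[C@@H]1O[C@H]1C=O | intermediate
12 | methyl (2Z,4S,5S)-4,5-epoxyhex-2-enoate, i.e. methyl (2Z)-3-[(2S,3S)-3-methyloxiran-2-yl]prop-2-enoate | C[C@@H]1O[C@H]1/C=C\C(=O)OC | intermediate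
13 | sodium (2Z,4S,5S)-4,5-epoxyhex-2-enoate | C[C@@H]1O[C@H]1/C=C\C(=O)[O-].[Na+] | intermediate
14 | (2Z,4S,5S)-4,5-epoxyhex-2-enoyl chloride (acid chloride, not isolated) | C[C@@H]1O[C@H]1/C=C\C(Cl)=O | intermediate
15 | 2,5-bis[(2Z,4S,5S)-4,5-epoxyhex-2-enoyloxy]-3,6-bis(4-hydroxyphenyl)-1,4-benzoquinone (CNP0407724.1) | C[C@@H]1O[C@H]1/C=C\C(=O)OC1=C(c2ccc(O)cc2)C(=O)C(OC(=O)/C=C\[C@@H]2O[C@H]2C)=C(c2ccc(O)cc2)C1=O | target

**Total step count:** 7. **Longest linear sequence:** 4 steps (1, 2, 3, 7 or 4, 5, 6, 7).

**Steps most likely to fail**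

Step 2. The ring closure may lose to self-aldol condensation of the enol-rich diketone, to O-acylation and lactonisation of the open-chain adduct, or to retro-Claisen cleavage under ethoxide. The fallback sets out from 3. Silylation (TMSCl, Et3N, NaI, MeCN) should give (1Z,3Z)-1,4-bis(4-methoxyphenyl)-2,3-bis(trimethylsilyloxy)buta-1,3-diene F1 (alkene geometry immaterial). Treatment of F1 with oxalyl chloride (TMSOTf cat., CH2Cl2, −78 °C to rt) is a Mukaiyama-type double C-acylation, in which the second, intramolecular acylation closes the same ring bond without base or free enolate. Aqueous work-up returns to the route at 6.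

Step 7. The phenols may be acylated in competition with the enol oxyanions, the second acylation may stall, or the activated acid may lose its Z geometry or open its epoxide before it is transferred. The fallback sets out from 7. TBSCl and imidazole in DMF should silylate all four hydroxyls to 2,5-bis(tert-butyldimethylsilyloxy)-3,6-bis[4-(tert-butyldimethylsilyloxy)phenyl]-1,4-benzoquinone F2. Its two quinone silyl enol ethers (vinylogous silyl esters) hydrolyse on work-up with dilute citric acid to give 2,5-dihydroxy-3,6-bis[4-(tert-butyldimethylsilyloxy)phenyl]-1,4-benzoquinone F3. Acylation of F3 with 14 (2,6-lutidine, CH2Cl2, −40 °C) should give the bis(silyl) diester F4, now with no free phenol present. HF·pyridine buffered with pyridine (THF, 0 °C) then cleaves the aryl silyl ethers and returns to the route at 15.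

Step 1. Wurtz-type homocoupling of the benzylic Grignard reagent, stalling at the mono-adduct chelate, or enolisation and air oxidation of the diketone may erode the double addition. The fallback sets out from 1. Transmetalation to the benzylcopper reagent (CuBr·SMe2, LiBr, THF, −78 °C) and coupling with oxalyl chloride (0.5 equiv) forms both acyl C–C bonds at the acid chloride level, where the non-basic organocopper neither adds to nor enolises the product. It returns to the route at 3 and makes no new compound.

**Further compounds**
F1 | step 2 | (1Z,3Z)-1,4-bis(4-methoxyphenyl)-2,3-bis(trimethylsilyloxy)buta-1,3-diene | COc1ccc(/C=C(\O[Si](C)(C)C)/C(O[Si](C)(C)C)=C/c2ccc(OC)cc2)cc1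
F2 | step 7 | 2,5-bis(tert-butyldimethylsilyloxy)-3,6-bis[4-(tert-butyldimethylsilyloxy)phenyl]-1,4-benzoquinone | CC(C)(C)[Si](C)(C)Oc1ccc(cc1)C1=C(O[Si](C)(C)C(C)(C)C)C(=O)C(c2ccc(O[Si](C)(C)C(C)(C)C)cc2)=C(O[Si](C)(C)C(C)(C)C)C1=O
F3 | step 7 | 2,5-dihydroxy-3,6-bis[4-(tert-butyldimethylsilyloxy)phenyl]-1,4-benzoquinone | CC(C)(C)[Si](C)(C)Oc1ccc(cc1)C1=C(O)C(=O)C(c2ccc(O[Si](C)(C)C(C)(C)C)cc2)=C(O)C1=O
F4 | step 7 | 2,5-bis[(2Z,4S,5S)-4,5-epoxyhex-2-enoyloxy]-3,6-bis[4-(tert-butyldimethylsilyloxy)phenyl]-1,4-benzoquinone | C[C@@H]1O[C@H]1/C=C\C(=O)OC1=C(c2ccc(O[Si](C)(C)C(C)(C)C)cc2)C(=O)C(OC(=O)/C=C\[C@@H]2O[C@H]2C)=C(c2ccc(O[Si](C)(C)C(C)(C)C)cc2)C1=O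
F0 | step 1 | none | none
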